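**Plan**
Retrosynthesis: the aryl ether bond O–C8'' and the C7''–aryl bond are cut first (glycerol unit from methyl (R)-glycerate and an aryl Grignard reagent); then the C7–C8 bond of ring A (tetrahydrofuran O/C7/C8/C8'/C9') is cut back to a benzyl ether of a ring-B ketone; then the benzyl ether O–C7 and the aldol bond C7'–C8'.
Forward: Evans syn-aldol, ring B (lactol, 2,3-dihydrofuran, tetrahydrofuran-3-one), ring A by photocyclization, removal of the helper hydroxyl at C8, then the side chain on the freed guaiacyl phenol.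
Enabling feature: C7 is a benzylic CH2 flanked by the ring-A oxygen and held δ to C8 through O–C9'–C8'; with C8 as the ring-B carbonyl, the excited ketone takes a hydrogen from C7 and the radical centres C7 and C8 join.
Stereochemistry: C7'/C8' from the (R)-benzyloxazolidinone aldol; C8 from the enforced cis ring fusion (kept when H replaces OH from the convex face); C7 from exo collapse of the biradical; C8'' from methyl (R)-glycerate with Mitsunobu inversion; C7'' from chelation-controlled reduction.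

Key step: step 11

Assumption: lignan numbering is used (C7–C9 guaiacyl half, primed atoms syringyl half, double-primed atoms glycerol unit; ring B = O/C7'/C8'/C8/C9); the SMILES is read as 7R,8S,7'R,8'S (both aryl groups exo on the cis-fused furofuran) and 7''R,8''S (erythro).
Abbreviations in names: Sy = 3,5-dimethoxy-4-(triisopropylsilyloxy)phenyl; BnG = 4-(benzyloxy)-3-methoxyphenyl.

Step 1
Reactants: 1 (R)-4-benzyloxazolidin-2-one; 2 pent-4-enoyl chloride
Product: 3 (R)-4-benzyl-3-(pent-4-enoyl)oxazolidin-2-one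
Conditions: Et3N, DMAP (cat.), CH2Cl2, 0 °C to rt
Reagents that add atoms: none
Why: N-acylation of the oxazolidinone by the acid chloride under DMAP catalysis (acyl transfer via the acylpyridinium ion), with the auxiliary stereocentre untouched.

Step 2
Reactants: 4 syringaldehyde
Product: 5 3,5-dimethoxy-4-(triisopropylsilyloxy)benzaldehyde
Conditions: TIPSOTf, 2,6-lutidine, CH2Cl2, 0 °C
Reagents that add atoms: triisopropylsilyl triflate, CC(C)[Si](OS(=O)(=O)C(F)(F)F)(C(C)C)C(C)C
Why: O-silylation of the hindered phenol with a reactive silyl triflate and a non-nucleophilic base, no stereocentre being involved.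

Step 3
Reactants: 3 (R)-4-benzyl-3-(pent-4-enoyl)oxazolidin-2-one; 5 3,5-dimethoxy-4-(triisopropylsilyloxy)benzaldehyde
Product: 8 (R)-4-benzyl-3-[(2R)-2-{(R)-hydroxy(Sy)methyl}pent-4-enoyl]oxazolidin-2-one, via boron enolate 6 (not isolated), via boron aldolate 7 (not isolated)
Conditions: Bu2BOTf, iPr2NEt, CH2Cl2, 0 °C; then 5, −78 to 0 °C; then H2O2, MeOH, pH 7 buffer
Reagents that add atoms: none
Why: Evans syn-aldol reaction, in which the (Z)-boron enolate reacts through a Zimmerman–Traxler chair and the benzyl group of the (R)-auxiliary blocks one enolate face, so that C8' and C7' are both set R (syn).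

Step 4
Reactants: 8 (R)-4-benzyl-3-[(2R)-2-{(R)-hydroxy(Sy)methyl}pent-4-enoyl]oxazolidin-2-one
Product: 11 (R)-4-benzyl-3-{[(2R,3R)-5-hydroxy-2-Sy-tetrahydrofuran-3-yl]carbonyl}oxazolidin-2-one (anomers), via diol 9 (not isolated), via aldehyde 10 (not isolated)
Conditions: OsO4 (cat.), NaIO4, 2,6-lutidine, dioxane/H2O, rt
Reagents that add atoms: osmium tetroxide, O=[Os](=O)(=O)=O; sodium periodate (terminal oxygen source), [Na+].[O-][I](=O)(=O)=O
Why: Lemieux–Johnson cleavage (dihydroxylation, then periodate glycol scission) of the terminal alkene, the aldehyde being trapped by the C7' hydroxyl as a five-membered lactol, with C7' and C8' untouched and the anomeric centre removed in step 5.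

Step 5
Reactants: 11 (R)-4-benzyl-3-{[(2R,3R)-5-hydroxy-2-Sy-tetrahydrofuran-3-yl]carbonyl}oxazolidin-2-one
Product: 13 (R)-4-benzyl-3-{[(2R,3R)-2-Sy-2,3-dihydrofuran-3-yl]carbonyl}oxazolidin-2-one, via anomeric mesylate 12 (not isolated)
Conditions: MsCl, Et3N, CH2Cl2, −40 °C to rt
Reagents that add atoms: none
Why: Mesylation–elimination of a 2-deoxy lactol (furanoid glycal synthesis), in which the anomeric mesylate ionizes to the oxocarbenium ion and loses the C8 proton to give the cyclic enol ether without touching C7' or C8'.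

Step 6
Reactants: 13 (R)-4-benzyl-3-{[(2R,3R)-2-Sy-2,3-dihydrofuran-3-yl]carbonyl}oxazolidin-2-one
Product: 14 [(2R,3S)-2-Sy-2,3-dihydrofuran-3-yl]methanol
Conditions: LiBH4, MeOH (1 equiv), THF, 0 °C
Reagents that add atoms: none
Why: Reductive cleavage of the N-acyloxazolidinone with LiBH4 gives the primary alcohol (C9') and returns the auxiliary, the enol ether and both stereocentres being inert to borohydride.

Step 7
Reactants: 15 4-(benzyloxy)-3-methoxybenzyl alcohol
Product: 16 4-(benzyloxy)-3-methoxybenzyl bromide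
Conditions: PBr3, Et2O, 0 °C
Reagents that add atoms: phosphorus tribromide, BrP(Br)Br
Why: Conversion of an electron-rich benzylic alcohol into the bromide with PBr3 (SN2 on the alkoxyphosphorus intermediate), no stereocentre involved.

Step 8
Reactants: 14 [(2R,3S)-2-Sy-2,3-dihydrofuran-3-yl]methanol; 16 4-(benzyloxy)-3-methoxybenzyl bromide
Product: 17 (2R,3S)-3-[(BnG-methoxy)methyl]-2-Sy-2,3-dihydrofuran
Conditions: NaH, Bu4NI (cat.), THF/DMF, 0 °C to rt
Reagents that add atoms: none
Why: Williamson ether synthesis (SN2 of the sodium alkoxide of 14 on the benzylic bromide) under basic conditions that the acid-labile enol ether tolerates, no stereocentre being affected.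

Step 9
Reactants: 17 (2R,3S)-3-[(BnG-methoxy)methyl]-2-Sy-2,3-dihydrofuran
Product: 19 (3R,4R,5R)-4-[(BnG-methoxy)methyl]-5-Sy-tetrahydrofuran-3-ol, via alkylborane 18 (not isolated)
Conditions: 9-BBN, THF, 0 °C to rt; then H2O2, aq. NaOAc, 0 °C
Reagents that add atoms: hydrogen peroxide, OO
Why: Hydroboration–oxidation of the cyclic enol ether places boron, then hydroxyl with retention, on C8 (β to oxygen by electronic control) anti to the C8' side chain, and the new carbinol centre is erased in step 10.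

Step 10
Reactants: 19 (3R,4R,5R)-4-[(BnG-methoxy)methyl]-5-Sy-tetrahydrofuran-3-ol
Product: 20 (4S,5R)-4-[(BnG-methoxy)methyl]-5-Sy-dihydrofuran-3(2H)-one
Conditions: Dess–Martin periodinane, NaHCO3, CH2Cl2, 0 °C to rt
Reagents that add atoms: none
Why: Dess–Martin oxidation under buffered neutral conditions gives the tetrahydrofuran-3-one, whose epimerizable C8' centre already holds the more stable trans arrangement to the C7' aryl group.

Step 11
Reactants: 20 (4S,5R)-4-[(BnG-methoxy)methyl]-5-Sy-dihydrofuran-3(2H)-one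
Product: 21 (7S,8R,7'R,8'S)-7-BnG-7'-Sy-furofuran-8-ol (cis-fused 2,6-diaryl-3,7-dioxabicyclo[3.3.0]octan-1-ol with both aryl groups exo)
Conditions: hν (350 nm, Pyrex), degassed benzene (0.01 M), rt
Reagents that add atoms: none
Why: Norrish–Yang photocyclization: n→π* excitation of the C8 ketone of ring B gives a triplet that abstracts the benzylic, ether-activated C7–H through a seven-membered transition state (1,6-hydrogen transfer; the γ position is the ether oxygen, so no γ-hydrogen competes), and the 1,5-biradical (C8 ketyl, C7 α-alkoxybenzyl) collapses by radical coupling to the C7–C8 bond. The closest known reaction type is the photocyclization of β-alkoxy ketones to 3-hydroxytetrahydrofurans, including cis-fused 8-hydroxyfurofurans from 4-(arylmethoxymethyl)tetrahydrofuran-3-ones. Ring A closes by 1,5-biradical recombination onto the ketyl carbon, a five-membered ring closure that can only be cis-fused to ring B. C8 is controlled by the O–C9' tether on C8' (C7 reaches only the face of C8 that carries C9', so the hydroxyl ends on the convex face), and C7 is controlled by the folded bicyclic transition state, in which the freely rotating C7 radical should place its aryl group on the convex (exo) face, away from ring B. The step needs site selectivity for C7–H (secured by geometry: C7'–H is β and out of reach, the protecting-group benzyl CH2 is remote), preference for hydrogen abstraction over Norrish α-cleavage (secured by the doubly activated C7–H), and exo selectivity at C7 (secured by the steric bias just described).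

Step 12
Reactants: 21 (7S,8R,7'R,8'S)-7-BnG-7'-Sy-furofuran-8-ol
Product: 22 methyl oxalate of 21 (8-O-C(O)CO2Me)
Conditions: MeO2CCOCl, DMAP, pyridine, CH2Cl2, 0 °C to rt
Reagents that add atoms: methyl chlorooxoacetate, COC(=O)C(Cl)=O
Why: Acylation of the hindered tertiary alcohol with the highly electrophilic methyl chlorooxoacetate under DMAP catalysis gives the mixed oxalate needed for radical C–O cleavage, with no change at any stereocentre.

Step 13
Reactants: 22 methyl oxalate of 21
Product: 23 (7R,8S,7'R,8'S)-7-BnG-7'-Sy-furofuran (4-O-benzyl-4'-O-triisopropylsilyl medioresinol of this series)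
Conditions: Bu3SnH, AIBN, toluene, 110 °C
Reagents that add atoms: none
Why: Radical deoxygenation of a tertiary methyl oxalate (Barton-type tin hydride chain), in which stannyl radical addition and β-scission give the tertiary C8 radical, which should take hydrogen from Bu3SnH on the convex face because only the cis-fused bicycle is accessible, setting C8 as S.

Step 14
Reactants: 23 (7R,8S,7'R,8'S)-7-BnG-7'-Sy-furofuran
Product: 24 (7R,8S,7'R,8'S)-4'-O-triisopropylsilyl medioresinol (free guaiacyl phenol)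
Conditions: H2 (1 atm), Pd/C, EtOAc, rt
Reagents that add atoms: none
Why: Hydrogenolysis of the benzyl aryl ether over palladium frees the guaiacyl phenol, the aryl silyl ether being inert and the reaction being stopped before the slower cleavage of the benzylic C–O bonds of the furofuran.

Step 15
Reactants: 25 methyl (R)-2,3-dihydroxypropanoate
Product: 26 methyl (R)-3-(tert-butyldimethylsilyloxy)-2-hydroxypropanoate
Conditions: TBSCl, imidazole, CH2Cl2, −20 to 0 °C
Reagents that add atoms: tert-butyldimethylsilyl chloride, CC(C)(C)[Si](C)(C)Cl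
Why: Selective silylation of the primary hydroxyl of the 1,2-diol with one equivalent of TBSCl at low temperature (steric control), leaving the C2 stereocentre and the secondary hydroxyl free.

Step 16
Reactants: 24 (7R,8S,7'R,8'S)-4'-O-triisopropylsilyl medioresinol; 26 methyl (R)-3-(tert-butyldimethylsilyloxy)-2-hydroxypropanoate
Product: 27 methyl (S)-3-(tert-butyldimethylsilyloxy)-2-(aryloxy)propanoate (aryloxy = 4-O of the furofuran 24)
Conditions: PPh3, DIAD, THF, 0 °C to rt
Reagents that add atoms: none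
Why: Mitsunobu etherification, in which the phenol of 24 displaces the phosphonium-activated secondary hydroxyl of 26 by SN2 with inversion, converting the R centre of the glycerate into the S centre C8''.

Step 17
Reactants: 28 4-bromo-2-methoxyphenol
Product: 29 (4-bromo-2-methoxyphenoxy)(tert-butyl)dimethylsilane
Conditions: TBSCl, imidazole, DMF, rt
Reagents that add atoms: tert-butyldimethylsilyl chloride, CC(C)(C)[Si](C)(C)Cl
Why: O-silylation of the phenol so that the aryl bromide can be turned into a Grignard reagent, no stereocentre being involved.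

Step 18
Reactants: 27 methyl (S)-3-(tert-butyldimethylsilyloxy)-2-(aryloxy)propanoate; 29 (4-bromo-2-methoxyphenoxy)(tert-butyl)dimethylsilane
Product: 31 (S)-1-[4-(tert-butyldimethylsilyloxy)-3-methoxyphenyl]-3-(tert-butyldimethylsilyloxy)-2-(aryloxy)propan-1-one, via Weinreb amide 30 (not isolated)
Conditions: MeNH(OMe)·HCl, iPrMgCl, THF, −20 °C; then ArMgBr (from 29, Mg, THF), −20 to 0 °C; aq. NH4Cl
Reagents that add atoms: none
Why: One-pot ester to ketone conversion through the Weinreb amide, whose chelated tetrahedral adduct with the aryl Grignard reagent resists over-addition and enolization until work-up, so that C8'' stays S.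

Step 19
Reactants: 31 (S)-aryl ketone
Product: 32 (7''R,8''S)-alcohol, the 4',4'',9''-tris-silyl ether of the target
Conditions: Zn(BH4)2, Et2O, −30 °C
Reagents that add atoms: none
Why: Chelation-controlled reduction (Cram cyclic model), in which zinc bridges the carbonyl and the α-aryloxy oxygen atoms and hydride attacks from the side of the small α-hydrogen, which should set C7'' as R (erythro to C8'').

Step 20
Reactants: 32 (7''R,8''S)-alcohol tris-silyl ether
Product: 33 target
Conditions: TBAF, AcOH, THF, 0 °C to rt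
Reagents that add atoms: none
Why: Fluoride-mediated cleavage of the two aryl silyl ethers and the primary alkyl silyl ether, buffered with acetic acid so that no strong base acts on the phenols or benzylic positions, should give the target without touching any stereocentre.

**Compound list**
1 | (R)-4-benzyloxazolidin-2-one | O=C1N[C@H](Cc2ccccc2)CO1 | starting material
2 | pent-4-enoyl chloride | C=CCCC(Cl)=O | starting material
3 | (R)-4-benzyl-3-(pent-4-enoyl)oxazolidin-2-one | C=CCCC(=O)N1[C@H](Cc2ccccc2)COC1=O | intermediate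
4 | syringaldehyde (4-hydroxy-3,5-dimethoxybenzaldehyde) | COc1cc(C=O)cc(OC)c1O | starting material
5 | 3,5-dimethoxy-4-(triisopropylsilyloxy)benzaldehyde | COc1cc(C=O)cc(OC)c1O[Si](C(C)C)(C(C)C)C(C)C | intermediate
6 | dibutylboron (Z)-enolate of 3 | C=CC/C=C(\OB(CCCC)CCCC)N1[C@H](Cc2ccccc2)COC1=O | intermediate
7 | dibutylboron aldolate of 8 | C=CC[C@H]([C@@H](OB(CCCC)CCCC)c1cc(OC)c(O[Si](C(C)C)(C(C)C)C(C)C)c(OC)c1)C(=O)N1[C@H](Cc2ccccc2)COC1=O | intermediate
8 | (R)-4-benzyl-3-[(2R)-2-{(R)-hydroxy(Sy)methyl}pent-4-enoyl]oxazolidin-2-one | C=CC[C@H]([C@@H](O)c1cc(OC)c(O[Si](C(C)C)(C(C)C)C(C)C)c(OC)c1)C(=O)N1[C@H](Cc2ccccc2)COC1=O | intermediate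
9 | 4,5-diol of 8 (both C4 epimers) | OCC(O)C[C@H]([C@@H](O)c1cc(OC)c(O[Si](C(C)C)(C(C)C)C(C)C)c(OC)c1)C(=O)N1[C@H](Cc2ccccc2)COC1=O | intermediate
10 | (R)-4-benzyl-3-[(2R)-2-{(R)-hydroxy(Sy)methyl}-4-oxobutanoyl]oxazolidin-2-one | O=CC[C@H]([C@@H](O)c1cc(OC)c(O[Si](C(C)C)(C(C)C)C(C)C)c(OC)c1)C(=O)N1[C@H](Cc2ccccc2)COC1=O | intermediate
11 | (R)-4-benzyl-3-{[(2R,3R)-5-hydroxy-2-Sy-tetrahydrofuran-3-yl]carbonyl}oxazolidin-2-one (anomers) | OC1C[C@@H](C(=O)N2[C@H](Cc3ccccc3)COC2=O)[C@H](c2cc(OC)c(O[Si](C(C)C)(C(C)C)C(C)C)c(OC)c2)O1 | intermediate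
12 | anomeric mesylate of 11 | CS(=O)(=O)OC1C[C@@H](C(=O)N2[C@H](Cc3ccccc3)COC2=O)[C@H](c2cc(OC)c(O[Si](C(C)C)(C(C)C)C(C)C)c(OC)c2)O1 | intermediate
13 | (R)-4-benzyl-3-{[(2R,3R)-2-Sy-2,3-dihydrofuran-3-yl]carbonyl}oxazolidin-2-one | C1=C[C@@H](C(=O)N2[C@H](Cc3ccccc3)COC2=O)[C@H](c2cc(OC)c(O[Si](C(C)C)(C(C)C)C(C)C)c(OC)c2)O1 | intermediate
14 | [(2R,3S)-2-Sy-2,3-dihydrofuran-3-yl]methanol | C1=C[C@@H](CO)[C@H](c2cc(OC)c(O[Si](C(C)C)(C(C)C)C(C)C)c(OC)c2)O1 | intermediate
15 | 4-(benzyloxy)-3-methoxybenzyl alcohol | COc1cc(CO)ccc1OCc1ccccc1 | starting material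
16 | 4-(benzyloxy)-3-methoxybenzyl bromide | COc1cc(CBr)ccc1OCc1ccccc1 | intermediate
17 | (2R,3S)-3-[(BnG-methoxy)methyl]-2-Sy-2,3-dihydrofuran | C1=C[C@@H](COCc2ccc(OCc3ccccc3)c(OC)c2)[C@H](c2cc(OC)c(O[Si](C(C)C)(C(C)C)C(C)C)c(OC)c2)O1 | intermediate
18 | B-alkyl-9-borabicyclo[3.3.1]nonane from 17 (boron on C8, trans to the C8' side chain) | C1CCC2CCCC1B2[C@H]1CO[C@@H](c2cc(OC)c(O[Si](C(C)C)(C(C)C)C(C)C)c(OC)c2)[C@@H]1COCc1ccc(OCc2ccccc2)c(OC)c1 | intermediate
19 | (3R,4R,5R)-4-[(BnG-methoxy)methyl]-5-Sy-tetrahydrofuran-3-ol | O[C@H]1CO[C@@H](c2cc(OC)c(O[Si](C(C)C)(C(C)C)C(C)C)c(OC)c2)[C@@H]1COCc1ccc(OCc2ccccc2)c(OC)c1 | intermediate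
20 | (4S,5R)-4-[(BnG-methoxy)methyl]-5-Sy-dihydrofuran-3(2H)-one | O=C1CO[C@@H](c2cc(OC)c(O[Si](C(C)C)(C(C)C)C(C)C)c(OC)c2)[C@@H]1COCc1ccc(OCc2ccccc2)c(OC)c1 | intermediate
21 | (7S,8R,7'R,8'S)-7-BnG-7'-Sy-furofuran-8-ol (both aryl groups exo, OH on the ring-fusion carbon C8) | COc1cc([C@@H]2OC[C@@H]3[C@@]2(O)CO[C@H]3c2cc(OC)c(O[Si](C(C)C)(C(C)C)C(C)C)c(OC)c2)ccc1OCc1ccccc1 | intermediate
22 | methyl oxalate of 21 | COc1cc([C@@H]2OC[C@@H]3[C@@]2(OC(=O)C(=O)OC)CO[C@H]3c2cc(OC)c(O[Si](C(C)C)(C(C)C)C(C)C)c(OC)c2)ccc1OCc1ccccc1 | intermediate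
23 | (7R,8S,7'R,8'S)-7-BnG-7'-Sy-furofuran (4-O-benzyl-4'-O-triisopropylsilyl medioresinol) | COc1cc([C@@H]2OC[C@@H]3[C@H]2CO[C@H]3c2cc(OC)c(O[Si](C(C)C)(C(C)C)C(C)C)c(OC)c2)ccc1OCc1ccccc1 | intermediate
24 | (7R,8S,7'R,8'S)-4'-O-triisopropylsilyl medioresinol | COc1cc([C@@H]2OC[C@@H]3[C@H]2CO[C@H]3c2cc(OC)c(O[Si](C(C)C)(C(C)C)C(C)C)c(OC)c2)ccc1O | intermediate
25 | methyl (R)-2,3-dihydroxypropanoate (methyl D-glycerate) | COC(=O)[C@H](O)CO | starting material
26 | methyl (R)-3-(tert-butyldimethylsilyloxy)-2-hydroxypropanoate | COC(=O)[C@H](O)CO[Si](C)(C)C(C)(C)C | intermediate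
27 | methyl (S)-3-(tert-butyldimethylsilyloxy)-2-(aryloxy)propanoate, aryloxy = 4-O of 24 | COC(=O)[C@H](CO[Si](C)(C)C(C)(C)C)Oc1ccc([C@@H]2OC[C@@H]3[C@H]2CO[C@H]3c2cc(OC)c(O[Si](C(C)C)(C(C)C)C(C)C)c(OC)c2)cc1OC | intermediate
28 | 4-bromo-2-methoxyphenol | COc1cc(Br)ccc1O | starting material
29 | (4-bromo-2-methoxyphenoxy)(tert-butyl)dimethylsilane | COc1cc(Br)ccc1O[Si](C)(C)C(C)(C)C | intermediate
30 | N-methoxy-N-methyl amide (Weinreb amide) of 27 | CON(C)C(=O)[C@H](CO[Si](C)(C)C(C)(C)C)Oc1ccc([C@@H]2OC[C@@H]3[C@H]2CO[C@H]3c2cc(OC)c(O[Si](C(C)C)(C(C)C)C(C)C)c(OC)c2)cc1OC | intermediate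
31 | (S)-aryl ketone (C7'' carbonyl, 8''S) | COc1cc(C(=O)[C@H](CO[Si](C)(C)C(C)(C)C)Oc2ccc([C@@H]3OC[C@@H]4[C@H]3CO[C@H]4c3cc(OC)c(O[Si](C(C)C)(C(C)C)C(C)C)c(OC)c3)cc2OC)ccc1O[Si](C)(C)C(C)(C)C | intermediate
32 | (7''R,8''S)-alcohol, 4',4'',9''-tris-silyl ether of the target | COc1cc([C@@H](O)[C@H](CO[Si](C)(C)C(C)(C)C)Oc2ccc([C@@H]3OC[C@@H]4[C@H]3CO[C@H]4c3cc(OC)c(O[Si](C(C)C)(C(C)C)C(C)C)c(OC)c3)cc2OC)ccc1O[Si](C)(C)C(C)(C)C | intermediate
33 | target | COc1cc([C@@H](O)[C@H](CO)Oc2ccc([C@@H]3OC[C@@H]4[C@H]3CO[C@H]4c3cc(OC)c(O)c(OC)c3)cc2OC)ccc1O | target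

**Step count and risks**
Total step count: 20. Longest linear sequence: 16 steps (from 4 through steps 2, 3, 4, 5, 6, 8, 9, 10, 11, 12, 13, 14, 16, 18, 19, 20).

Steps most likely to fail:

Step 11. The biradical may close with poor facial bias at C7 (aryl turning to the concave face), or α-cleavage of the excited tetrahydrofuran-3-one may outrun hydrogen abstraction. The fallback is ionic and sets out from 14. Commercial 4-(benzyloxy)-3-methoxybenzaldehyde is converted into its dimethyl acetal F1 (HC(OMe)3, TsOH cat., MeOH). Acetal exchange of F1 with the hydroxyl of 14 under TMSOTf (CH2Cl2, −20 °C) gives an oxocarbenium ion at C7, which is attacked by C8 of the enol ether; methanol caps the new C9 oxocarbenium ion to give the bicyclic methyl acetal F2. Et3SiH with BF3·OEt2 (−78 °C) reduces the C9 acetal to the furofuran F3, which by analogy with related cyclizations is expected to carry the new aryl group endo (the C7 epimer of 23). Acid-mediated equilibration of the benzylic ether centre (HCl cat. in dioxane) should then give 23 together with F3; the two are separated and F3 is resubmitted. The route is rejoined at 23.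

Step 13. The tin hydride chain may fail to propagate at the hindered tertiary oxalate, or the oxalate may eliminate or hydrolyse back to 21. The fallback sets out from 21 and generates the same C8 radical reductively. 21 is treated with oxalyl chloride, then N-hydroxyphthalimide and Et3N, to give the tert-alkyl N-phthalimidoyl oxalate F4. Visible-light fragmentation of F4 (Ru(bpy)3(PF6)2 cat., Hantzsch ester, iPr2NEt·HBF4, blue LEDs, CH2Cl2/THF) proceeds by single-electron reduction of the phthalimide and loss of phthalimide and two molecules of CO2; the C8 radical is then quenched by the Hantzsch ester from the convex face. The route is rejoined at 23.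

Step 19. Chelation between the carbonyl and the aryloxy oxygen may be incomplete, so that the open Felkin–Anh pathway erodes facial selectivity. The fallback sets out from 31 and sets C7'' by substitution instead. Reduction under non-chelating conditions with a bulky hydride (LiBH(s-Bu)3, THF, −78 °C) should give the threo alcohol F5 (7''S,8''S). Mitsunobu esterification with 4-nitrobenzoic acid (PPh3, DIAD) inverts C7'' to give the 4-nitrobenzoate F6 (7''R,8''S). Reductive removal of the ester with i-Bu2AlH (CH2Cl2, −78 °C) comes back to the route at 32.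

**Further compounds**
F1 | step 11 | 4-(benzyloxy)-3-methoxybenzaldehyde dimethyl acetal | COc1cc(C(OC)OC)ccc1OCc1ccccc1
F2 | step 11 | bicyclic methyl acetal: 9-methoxy derivative of the C7 epimer of 23 (guaiacyl aryl endo, C9 anomers) | COc1cc([C@H]2OC[C@@H]3[C@H]2C(OC)O[C@H]3c2cc(OC)c(O[Si](C(C)C)(C(C)C)C(C)C)c(OC)c2)ccc1OCc1ccccc1
F3 | step 11 | C7 epimer of 23 (7S,8S,7'R,8'S; guaiacyl aryl endo) | COc1cc([C@H]2OC[C@@H]3[C@H]2CO[C@H]3c2cc(OC)c(O[Si](C(C)C)(C(C)C)C(C)C)c(OC)c2)ccc1OCc1ccccc1
F4 | step 13 | N-phthalimidoyl oxalate of 21 | COc1cc([C@@H]2OC[C@@H]3[C@@]2(OC(=O)C(=O)ON2C(=O)c4ccccc4C2=O)CO[C@H]3c2cc(OC)c(O[Si](C(C)C)(C(C)C)C(C)C)c(OC)c2)ccc1OCc1ccccc1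
F5 | step 19 | threo alcohol (7''S,8''S), C7'' epimer of 32 | COc1cc([C@H](O)[C@H](CO[Si](C)(C)C(C)(C)C)Oc2ccc([C@@H]3OC[C@@H]4[C@H]3CO[C@H]4c3cc(OC)c(O[Si](C(C)C)(C(C)C)C(C)C)c(OC)c3)cc2OC)ccc1O[Si](C)(C)C(C)(C)C
F6 | step 19 | 4-nitrobenzoate of 32 (7''R,8''S) | COc1cc([C@@H](OC(=O)c2ccc(cc2)[N+](=O)[O-])[C@H](CO[Si](C)(C)C(C)(C)C)Oc2ccc([C@@H]3OC[C@@H]4[C@H]3CO[C@H]4c3cc(OC)c(O[Si](C(C)C)(C(C)C)C(C)C)c(OC)c3)cc2OC)ccc1O[Si](C)(C)C(C)(C)C
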